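## The problem

The target 12 is a 2-aryl-3-(hydroxymethyl)-2,3-dihydrobenzofuran. Ring A (the benzo ring) carries a methoxy group at C7 and a methyl propanoate chain at C5; the dihydrofuran ring carries ring B (4-hydroxy-3,5-dimethoxyphenyl) at C2 and CH2OH at C3. C2 (S) and C3 (R) are adjacent and trans. While C3 bears a carbonyl group it is epimerisable and trans is the stable arrangement, so C2 can hold C3, but C2 itself, a benzylic ether carbon, must be set absolutely. Two carboxyl-level carbons must finish at different oxidation levels (CH2OH at C3, CO2Me on the chain) and must stay distinguishable throughout. The free phenol of ring B lies para to C2, so the benzylic C2–O1 bond can open through a para-quinone methide under acid, base or oxidants; forcing hydrogenolysis can cut the same bond, and the methyl ester excludes hydroxide and unselective hydride late in the route. The enabling feature is that the O1–C2 bond and the C3–CH2OH bond lie anti across C2–C3. Both can therefore be delivered in one anti addition to the double bond of an (E)-stilbene that already joins ring A to ring B, with O1 as the ortho phenol oxygen of ring A and the hydroxymethyl carbon coming from carbon monoxide.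

## Retrosynthesis

**12 to 11.** No skeletal bond is cut: the C3 hydroxymethyl group of 12 is traced to a C3 carboxylic acid in 11, and the chain keeps its methyl ester. An acid beside an ester is the one pair of carboxyl derivatives that an electrophilic hydride separates cleanly in favour of the acid. The neighbouring choice, two different esters, would need a later ester exchange and an acid treatment of a benzylic ether that ionises easily. Compound 11 is no smaller, but its C3 carbon is a carbonyl carbon, which is what a carbonylation delivers. The forward step must reduce the acid without touching the ester, the free phenol or the C2–O1 bond.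

**11 to 10.** The two O–CH2Ph bonds are cut: the benzyl ester at C3 and the benzyl ether of the ring B phenol. A simple alkyl ester at C3 would be a second ester of the same kind as the chain ester. A benzyl ester is orthogonal to it and falls in the same hydrogenolysis that frees the phenol, which must stay masked through every palladium and oxidant step. Compound 10 is fully protected and non-polar. The forward step must cleave two primary O-benzyl groups and spare the ring-bound benzylic C2–O1 bond.

**10 to 7, 8 and 9 (key disconnection).** The O1–C2 bond and the C3–C(=O) bond are cut, together with the acyl C–O bond to 9. Cutting C2–C3 instead would need two separately made reactive partners. Cutting only O1–C2 would leave the C3 stereocentre to be made on its own. This cut removes the ring and both stereocentres at once. The precursor 7 is a flat, achiral (E)-stilbene that holds every carbon of rings A and B and of the chain; the remaining carbon is carbon monoxide (8). The forward reaction must let the ligand on palladium choose the alkene face, add oxygen and carbon anti, insert 8 faster than β-hydride elimination, and close a ring in the 5-endo mode.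

**7 to 6 and 3.** The bond between ring A and the alkene carbon that becomes C3 is cut (Heck reaction). A carbonyl olefination between the two rings would need an ortho-formyl phenol and would give E/Z mixtures. The Heck reaction gives the (E)-alkene by its mechanism, and both partners are two steps from commercial phenols. The forward reaction must arylate the terminal alkene carbon and tolerate the free ortho phenol.

**6 to 5 to 4.** The C–I bond is cut and then the methyl ester O–CH3 bond. In 5 the hydroxyl group directs iodine to its only free ortho position, and 4 is a commercial acid. The chain is carried as the methyl ester of the target from the start, so it needs no later adjustment.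

**3 to 2 to 1.** The vinyl C=C bond is cut (Wittig methylenation of aldehyde 2), then the O–benzyl bond, which leads to commercial 1. The benzyl ether is the protecting group that the endgame removes together with the benzyl ester.

## Roads not taken

**Alternative 1:** Ring A itself is cut (C3a–C7a, C6–C7 and C7–O), back to the ethynyl ether A2, in which a 2,4-disubstituted furan is tethered through the C3–C2–O1 unit. Forward, (Ph3P)AuNTf2 (monovalent gold) activates the alkynyl ether, furan C2 attacks the oxygen-bearing alkyne carbon, and the furan opens and recloses to the phenol A1, with ring A fused to the new dihydrofuran ring. Its merit is that both stereocentres are made in the acyclic precursor by conventional stereocontrol before any ring forms, and that the furan substitution fixes the ring A pattern. Its weak points: the asymmetric problem is moved, not solved; A2 is an acid-sensitive ynol ether of a hindered secondary benzylic alcohol; and a benzene ring that can be bought is built instead. After the key step the route still needs O-methylation at C7, silyl removal, two oxidations and esterification of the chain, and two debenzylations. Ynol ethers are not established partners in this phenol synthesis, so the novelty risk is no lower than in the chosen plan. In certainty of configuration this road is better. The chosen plan sets against it eight steps in all, two commercial aromatic building blocks with the right oxygenation, and both stereocentres from one catalytic step.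

**Alternative 2:** C2–C3 and O1–C2 are cut: ring A brings C3 as an ortho-quinone methide released from the sulfone A4, and ring B brings C2 as the ylide of the chiral sulfonium salt A5 of the appropriate hand. Forward, Cs2CO3 eliminates sulfinate from A4 and deprotonates A5; the ylide carbon adds to C3 and is displaced at C2 by the phenoxide, which gives the trans dihydrobenzofuran A3. The merits are real: this [4+1] annulation is an established reaction class, it is convergent, and A3 arrives at the right oxidation level with the methyl ester in place, so its endgame (desilylation, hydrogenolysis) is as short as the chosen one. In precedent this road is better. Its weak points for this target: the quinone methide carries an alkyl group with an α-hydrogen and a β-silyloxy group and can tautomerise to a vinylphenol; the ylide is a semi-stabilised benzyl ylide of an electron-rich ring, for which enantiocontrol is less secure; the chiral sulfide is stoichiometric; and both new centres depend on two facial selections at once. The chosen plan sets against it catalytic chirality, a stable achiral precursor, and a trans relationship fixed by the mechanism of anti addition.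

**Alternative 3:** Only O1–C2 is cut, back to the diarylpropanol A7, which carries the single stereocentre C3 and both free phenols. Forward, Ag2O (monovalent silver) oxidises the syringyl phenol of A7 to its para-quinone methide; the ring A phenol adds to the exocyclic carbon in a 5-exo closure and gives A6 with the C2 aryl trans to the C3 substituent. The merits: every reaction type is known, the ring closure is favourable, only one stereocentre must be made, and no pressure equipment is needed. As the conservative road it is better than the chosen plan. Its weak points: the lone stereocentre still costs an auxiliary or an asymmetric hydrogenation; the oxidant must discriminate between two electron-rich phenols; and the quinone methide has a hydrogen at C3 and can tautomerise to a stilbene, which would erase that stereocentre. The chain is also missing in A6 and must be added at the aryl bromide by a Heck reaction with an acrylate ester and then hydrogenated, with a phenol and an alcohol free. The chosen plan sets against it a shorter sequence, the complete carbon skeleton before the ring closes, and both centres from one enantioselective step.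

Key step: step 6

Assumption: one antipode of the bis(oxazoline) ligand is taken to give the 2S series; the sense of induction is to be established on the first run.

## Route

Step 1
Reactants: 1 syringaldehyde (4-hydroxy-3,5-dimethoxybenzaldehyde)
Product: 2 4-(benzyloxy)-3,5-dimethoxybenzaldehyde
Conditions: BnBr, K2CO3, DMF, 60 °C
Reagents that add atoms: benzyl bromide, BrCc1ccccc1
Why: Williamson ether synthesis: K2CO3 forms the phenoxide of 1, which is para to the aldehyde and therefore acidic, and the primary benzylic bromide alkylates it on oxygen; no stereocentre is involved.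

Step 2
Reactants: 2 4-(benzyloxy)-3,5-dimethoxybenzaldehyde
Product: 3 2-(benzyloxy)-5-ethenyl-1,3-dimethoxybenzene (4-benzyloxy-3,5-dimethoxystyrene)
Conditions: Ph3PCH3Br, KOtBu, THF, 0 °C to rt
Reagents that add atoms: methyltriphenylphosphonium bromide, C[P+](c1ccccc1)(c1ccccc1)c1ccccc1.[Br-]
Why: Wittig methylenation of an aromatic aldehyde with the non-stabilised ylide made from the phosphonium salt and KOtBu; the benzyl ether keeps the styrene from the quinone methide chemistry of a free 4-hydroxystyrene.

Step 3
Reactants: 4 3-(4-hydroxy-3-methoxyphenyl)propanoic acid
Product: 5 methyl 3-(4-hydroxy-3-methoxyphenyl)propanoate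
Conditions: MeOH, H2SO4 (cat.), reflux
Reagents that add atoms: methanol, CO
Why: Fischer esterification in excess methanol; the phenol does not react, and the ester formed is the one the target keeps.

Step 4
Reactants: 5 methyl 3-(4-hydroxy-3-methoxyphenyl)propanoate
Product: 6 methyl 3-(4-hydroxy-3-iodo-5-methoxyphenyl)propanoate
Conditions: NIS, p-TsOH·H2O (10 mol%), MeCN, 0 °C to rt
Reagents that add atoms: N-iodosuccinimide, O=C1CCC(=O)N1I
Why: Electrophilic aromatic iodination: the free hydroxyl is the strongest director on ring A, its para position is occupied by the chain and one ortho position by the methoxy group, so iodine should enter the remaining ortho position, as halogenation of 4-substituted 2-methoxyphenols does.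

Step 5
Reactants: 6 methyl 3-(4-hydroxy-3-iodo-5-methoxyphenyl)propanoate; 3 2-(benzyloxy)-5-ethenyl-1,3-dimethoxybenzene
Product: 7 methyl 3-{3-[(E)-2-(4-benzyloxy-3,5-dimethoxyphenyl)ethenyl]-4-hydroxy-5-methoxyphenyl}propanoate
Conditions: Pd(OAc)2 (5 mol%), P(o-tol)3 (10 mol%), Et3N, DMF, 90 °C
Reagents that add atoms: none
Why: Mizoroki–Heck reaction of an aryl iodide with a styrene: syn carbopalladation at the terminal carbon followed by syn β-hydride elimination should give the (E)-stilbene; ortho-iodophenols are accepted substrates, and the esters and the benzyl ether are inert to Et3N in DMF.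

Step 6
Reactants: 7 methyl 3-{3-[(E)-2-(4-benzyloxy-3,5-dimethoxyphenyl)ethenyl]-4-hydroxy-5-methoxyphenyl}propanoate; 8 carbon monoxide; 9 benzyl alcohol
Product: 10 benzyl (2S,3S)-2-[4-(benzyloxy)-3,5-dimethoxyphenyl]-7-methoxy-5-(3-methoxy-3-oxopropyl)-2,3-dihydro-1-benzofuran-3-carboxylate (trans)
Conditions: Pd(OCOCF3)2 (10 mol%), 2,2'-(propane-2,2-diyl)bis(4-phenyl-4,5-dihydro-1,3-oxazole) (12 mol%, the antipode that furnishes (2S,3S)-10), p-benzoquinone (2 equiv), CO (40 bar), BnOH (10 equiv), CH2Cl2, 0 °C
Reagents that add atoms: none
Why: Proposed new method: the cationic bis(oxazoline)palladium trifluoroacetate (divalent palladium) should bind the stilbene double bond of 7, and the ortho phenol oxygen should attack C2, where positive charge is stabilised by ring B, from the face opposite the metal; this closes the dihydrofuran ring in a 5-endo-trig mode, which is open to an alkene activated as an electrophile. The C3–Pd bond so formed inserts 8 with retention and 9 cleaves the acylpalladium to the benzyl ester, after which p-benzoquinone returns zerovalent palladium to the divalent state. The closest known reaction types are the intramolecular alkoxycarbonylation of alkenols (oxypalladation, CO insertion, alcoholysis), the enantioselective Wacker-type cyclisation of 2-allylphenols with Pd(OCOCF3)2, chiral bis(oxazoline)-type ligands and benzoquinone, the oxidative 5-endo cyclisation of 2-hydroxystilbenes to 2-arylbenzofurans and the carbonylative cyclisation of 2-alkynylphenols; the combination on a 1,2-disubstituted alkene in the 5-endo mode is not established. C2 is controlled by the chiral ligand, which chooses the alkene face that carries palladium and thereby the face that the oxygen attacks. C3 is controlled by the (E)-geometry of 7 through anti addition and insertion with retention, which places the ester trans to ring B; trans is also the stable C3 epimer, so the product cannot drift to cis afterwards. Any cis ester would signal syn oxypalladation, has the opposite configuration at C2 and is to be removed by chromatography, not epimerised. Regioselectivity is secured by the tether (only attack at C2 closes a ring) and selectivity for the tethered phenol over 9 by intramolecularity, while selectivity for CO insertion over β-hydride elimination of the syn C2–H (which would give the 2-arylbenzofuran) has to come from the CO pressure and the low temperature.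

Step 7
Reactants: 10 benzyl (2S,3S)-2-[4-(benzyloxy)-3,5-dimethoxyphenyl]-7-methoxy-5-(3-methoxy-3-oxopropyl)-2,3-dihydro-1-benzofuran-3-carboxylate
Product: 11 (2S,3S)-2-(4-hydroxy-3,5-dimethoxyphenyl)-7-methoxy-5-(3-methoxy-3-oxopropyl)-2,3-dihydro-1-benzofuran-3-carboxylic acid (trans)
Conditions: H2 (1 atm), 10% Pd/C, EtOAc/MeOH, rt
Reagents that add atoms: none
Why: Catalytic hydrogenolysis: the benzyl ester and the aryl benzyl ether are both primary O-benzyl groups and should be cleaved at 1 atm well before the secondary, ring-bound benzylic C2–O1 bond; no base is present, so neither stereocentre is touched.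

Step 8
Reactants: 11 (2S,3S)-2-(4-hydroxy-3,5-dimethoxyphenyl)-7-methoxy-5-(3-methoxy-3-oxopropyl)-2,3-dihydro-1-benzofuran-3-carboxylic acid
Product: 12 methyl 3-[(2S,3R)-2-(4-hydroxy-3,5-dimethoxyphenyl)-3-(hydroxymethyl)-7-methoxy-2,3-dihydro-1-benzofuran-5-yl]propanoate (trans; the target)
Conditions: BH3·THF (3 equiv), THF, 0 °C to rt; then MeOH
Reagents that add atoms: none
Why: Chemoselective borane reduction of a carboxylic acid in the presence of an ester: the acid forms an acyloxyborane that is reduced rapidly, while the chain methyl ester reacts only slowly with this electrophilic hydride; C3 keeps its configuration, and its descriptor changes from S to R only because the substituent priorities change.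

## Compound list

1 | syringaldehyde (4-hydroxy-3,5-dimethoxybenzaldehyde) | COc1cc(C=O)cc(OC)c1O | starting material
2 | 4-(benzyloxy)-3,5-dimethoxybenzaldehyde | O=Cc1cc(OC)c(OCc2ccccc2)c(OC)c1 | intermediate
3 | 2-(benzyloxy)-5-ethenyl-1,3-dimethoxybenzene | C=Cc1cc(OC)c(OCc2ccccc2)c(OC)c1 | intermediate
4 | 3-(4-hydroxy-3-methoxyphenyl)propanoic acid | O=C(O)CCc1ccc(O)c(OC)c1 | starting material
5 | methyl 3-(4-hydroxy-3-methoxyphenyl)propanoate | COC(=O)CCc1ccc(O)c(OC)c1 | intermediate
6 | methyl 3-(4-hydroxy-3-iodo-5-methoxyphenyl)propanoate | COC(=O)CCc1cc(OC)c(O)c(I)c1 | intermediate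
7 | methyl 3-{3-[(E)-2-(4-benzyloxy-3,5-dimethoxyphenyl)ethenyl]-4-hydroxy-5-methoxyphenyl}propanoate | COC(=O)CCc1cc(OC)c(O)c(/C=C/c2cc(OC)c(OCc3ccccc3)c(OC)c2)c1 | intermediate
8 | carbon monoxide | [C-]#[O+] | starting material
9 | benzyl alcohol | OCc1ccccc1 | starting material
10 | benzyl (2S,3S)-2-[4-(benzyloxy)-3,5-dimethoxyphenyl]-7-methoxy-5-(3-methoxy-3-oxopropyl)-2,3-dihydro-1-benzofuran-3-carboxylate | COC(=O)CCc1cc(OC)c2c(c1)[C@H](C(=O)OCc1ccccc1)[C@@H](c1cc(OC)c(OCc3ccccc3)c(OC)c1)O2 | intermediate
11 | (2S,3S)-2-(4-hydroxy-3,5-dimethoxyphenyl)-7-methoxy-5-(3-methoxy-3-oxopropyl)-2,3-dihydro-1-benzofuran-3-carboxylic acid | COC(=O)CCc1cc(OC)c2c(c1)[C@H](C(=O)O)[C@@H](c1cc(OC)c(O)c(OC)c1)O2 | intermediate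
12 | methyl 3-[(2S,3R)-2-(4-hydroxy-3,5-dimethoxyphenyl)-3-(hydroxymethyl)-7-methoxy-2,3-dihydro-1-benzofuran-5-yl]propanoate | COC(=O)CCc1cc(OC)c2c(c1)[C@H](CO)[C@@H](c1cc(OC)c(O)c(OC)c1)O2 | target

## Step count and least certain steps

Total: 8 steps. Longest linear sequence: 6 steps (steps 1, 2, 5, 6, 7, 8; the branch through steps 3 and 4 is equally long).

**Step 6 (key step, the one new method of the route).** Three processes are most likely to fail it. β-Hydride elimination from the C3 alkylpalladium may outrun CO insertion, because the C2–H lies syn to the metal and elimination leads to an aromatic benzofuran. Syn oxypalladation may compete with anti, and facial discrimination may be weak, because the 5-endo transition state is late and cation-like and the phenoxide can also bind palladium. The oxidant may be consumed in oxidative carbonylation of 9. Chloride additives and CO pressure are the levers inside the step.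

The fallback uses known chemistry, sets out from 2 and 6 and returns at 10.
- NaBH4 in MeOH should reduce 2 to [4-(benzyloxy)-3,5-dimethoxyphenyl]methanol F1.
- Mitsunobu etherification of phenol 6 with F1 (PPh3, DIAD, THF) should give methyl 3-(4-{[4-(benzyloxy)-3,5-dimethoxyphenyl]methoxy}-3-iodo-5-methoxyphenyl)propanoate F2.
- Palladium-catalysed coupling of F2 with the Reformatsky reagent of benzyl bromoacetate (BrZnCH2CO2Bn, Pd(dba)2, P(tBu)3, THF) should give benzyl 2-[2-{[4-(benzyloxy)-3,5-dimethoxyphenyl]methoxy}-3-methoxy-5-(3-methoxy-3-oxopropyl)phenyl]acetate F3.
- Diazo transfer (4-acetamidobenzenesulfonyl azide, DBU, MeCN) should give benzyl 2-diazo-2-[2-{[4-(benzyloxy)-3,5-dimethoxyphenyl]methoxy}-3-methoxy-5-(3-methoxy-3-oxopropyl)phenyl]acetate F4.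
- Intramolecular carbenoid C–H insertion into the benzylic ether CH2, catalysed by Rh2(R-PTTL)4 (dirhodium tetrakis[N-phthaloyl-(R)-tert-leucinate], or its antipode if that gives the 2S series), forms C2–C3. It should give the cis ester benzyl (2S,3R)-2-[4-(benzyloxy)-3,5-dimethoxyphenyl]-7-methoxy-5-(3-methoxy-3-oxopropyl)-2,3-dihydro-1-benzofuran-3-carboxylate F5.
- DBU in CH2Cl2 should epimerise C3 of F5 to the trans ester 10; here C2 is already correct, so equilibration is safe.

**Step 5.** The ortho phenoxide may slow oxidative addition and hold the catalyst, some arylation may occur at the internal alkene carbon, and the electron-rich styrene 3 may oligomerise at 90 °C. The fallback sets out from 2 and 6 and returns at 7. Takai-type boryl-olefination of 2 (Cl2CHBpin, CrCl2, LiI, THF) should give 2-[(E)-2-(4-benzyloxy-3,5-dimethoxyphenyl)ethenyl]-4,4,5,5-tetramethyl-1,3,2-dioxaborolane F6. Suzuki–Miyaura coupling of F6 with 6 (Pd(PPh3)4, K2CO3, dioxane/H2O, 80 °C) should then give 7 with the alkene geometry fixed by the boronate.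

**Step 7.** Over-reduction is the risk: C2–O1 is itself a benzylic aryl ether activated by ring B, and hydrogenolytic ring opening may compete once the two benzyl groups are gone. The fallback sets out from 10 and returns at 11. BCl3 with pentamethylbenzene in CH2Cl2 at −78 °C removes both benzyl groups by Lewis-acid dealkylation, without hydrogen or palladium. At this stage the electron-withdrawing carboxyl group at C3 disfavours ionisation at C2. This fallback makes no compound outside the list (entry F0).

**Step 8.** Chemoselectivity may erode: the acid is α-branched and hindered, so its reduction may be slow enough for the unhindered chain ester to be attacked, and borane as a Lewis acid may assist ionisation of C2–O1 next to the free para phenol. The fallback sets out from 11, returns at 12, and replaces electrophilic hydride by nucleophilic hydride on an activated acyl group.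
- Isobutyl chloroformate (2.2 equiv) and N-methylmorpholine in THF at −15 °C should give the mixed anhydride (2S,3S)-2-[4-(isobutoxycarbonyloxy)-3,5-dimethoxyphenyl]-7-methoxy-5-(3-methoxy-3-oxopropyl)-2,3-dihydro-1-benzofuran-3-carboxylic isobutyl carbonic anhydride F7, which is not isolated.
- NaBH4 in THF/H2O at 0 °C should reduce only the anhydride carbonyl and give 4-[(2S,3R)-3-(hydroxymethyl)-7-methoxy-5-(3-methoxy-3-oxopropyl)-2,3-dihydro-1-benzofuran-2-yl]-2,6-dimethoxyphenyl isobutyl carbonate F8.
- K2CO3 in MeOH at rt should cleave the aryl carbonate of F8 to 12.

## Further compounds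

F1 | step 6 | [4-(benzyloxy)-3,5-dimethoxyphenyl]methanol | OCc1cc(OC)c(OCc2ccccc2)c(OC)c1
F2 | step 6 | methyl 3-(4-{[4-(benzyloxy)-3,5-dimethoxyphenyl]methoxy}-3-iodo-5-methoxyphenyl)propanoate | COC(=O)CCc1cc(OC)c(OCc2cc(OC)c(OCc3ccccc3)c(OC)c2)c(I)c1
F3 | step 6 | benzyl 2-[2-{[4-(benzyloxy)-3,5-dimethoxyphenyl]methoxy}-3-methoxy-5-(3-methoxy-3-oxopropyl)phenyl]acetate | COC(=O)CCc1cc(OC)c(OCc2cc(OC)c(OCc3ccccc3)c(OC)c2)c(CC(=O)OCc2ccccc2)c1
F4 | step 6 | benzyl 2-diazo-2-[2-{[4-(benzyloxy)-3,5-dimethoxyphenyl]methoxy}-3-methoxy-5-(3-methoxy-3-oxopropyl)phenyl]acetate | COC(=O)CCc1cc(OC)c(OCc2cc(OC)c(OCc3ccccc3)c(OC)c2)c(C(=[N+]=[N-])C(=O)OCc2ccccc2)c1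
F5 | step 6 | benzyl (2S,3R)-2-[4-(benzyloxy)-3,5-dimethoxyphenyl]-7-methoxy-5-(3-methoxy-3-oxopropyl)-2,3-dihydro-1-benzofuran-3-carboxylate (cis) | COC(=O)CCc1cc(OC)c2c(c1)[C@@H](C(=O)OCc1ccccc1)[C@@H](c1cc(OC)c(OCc3ccccc3)c(OC)c1)O2
F6 | step 5 | 2-[(E)-2-(4-benzyloxy-3,5-dimethoxyphenyl)ethenyl]-4,4,5,5-tetramethyl-1,3,2-dioxaborolane | CC1(C)OB(/C=C/c2cc(OC)c(OCc3ccccc3)c(OC)c2)OC1(C)C
F0 | step 7 | none | none
F7 | step 8 | (2S,3S)-2-[4-(isobutoxycarbonyloxy)-3,5-dimethoxyphenyl]-7-methoxy-5-(3-methoxy-3-oxopropyl)-2,3-dihydro-1-benzofuran-3-carboxylic isobutyl carbonic anhydride | COC(=O)CCc1cc(OC)c2c(c1)[C@H](C(=O)OC(=O)OCC(C)C)[C@@H](c1cc(OC)c(OC(=O)OCC(C)C)c(OC)c1)O2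
F8 | step 8 | 4-[(2S,3R)-3-(hydroxymethyl)-7-methoxy-5-(3-methoxy-3-oxopropyl)-2,3-dihydro-1-benzofuran-2-yl]-2,6-dimethoxyphenyl isobutyl carbonate | COC(=O)CCc1cc(OC)c2c(c1)[C@H](CO)[C@@H](c1cc(OC)c(OC(=O)OCC(C)C)c(OC)c1)O2
A1 | alternative 1 | (2S,3R)-3-(benzyloxymethyl)-2-(4-benzyloxy-3,5-dimethoxyphenyl)-5-[3-(tert-butyldimethylsilyloxy)propyl]-2,3-dihydrobenzofuran-7-ol | CC(C)(C)[Si](C)(C)OCCCc1cc(O)c2c(c1)[C@H](COCc1ccccc1)[C@@H](c1cc(OC)c(OCc3ccccc3)c(OC)c1)O2
A2 | alternative 1 | tert-butyl(3-{5-[(2R,3S)-1-(benzyloxy)-3-(4-benzyloxy-3,5-dimethoxyphenyl)-3-(ethynyloxy)propan-2-yl]furan-3-yl}propoxy)dimethylsilane | CC(C)(C)[Si](C)(C)OCCCc1coc(c1)[C@H](COCc1ccccc1)[C@@H](c1cc(OC)c(OCc2ccccc2)c(OC)c1)OC#C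
A3 | alternative 2 | methyl 3-[(2S,3R)-2-(4-benzyloxy-3,5-dimethoxyphenyl)-3-(tert-butyldimethylsilyloxymethyl)-7-methoxy-2,3-dihydrobenzofuran-5-yl]propanoate | COC(=O)CCc1cc(OC)c2c(c1)[C@H](CO[Si](C)(C)C(C)(C)C)[C@@H](c1cc(OC)c(OCc3ccccc3)c(OC)c1)O2
A4 | alternative 2 | methyl 3-{3-[2-(tert-butyldimethylsilyloxy)-1-(4-methylbenzenesulfonyl)ethyl]-4-hydroxy-5-methoxyphenyl}propanoate (racemic) | COC(=O)CCc1cc(OC)c(O)c(C(CO[Si](C)(C)C(C)(C)C)S(=O)(=O)c2ccc(C)cc2)c1
A5 | alternative 2 | trans-1-{[4-(benzyloxy)-3,5-dimethoxyphenyl]methyl}-2,5-dimethylthiolan-1-ium trifluoromethanesulfonate (one enantiomer, written without its hand shown) | CC1CCC(C)[S+]1Cc1cc(OC)c(OCc2ccccc2)c(OC)c1.[O-]S(=O)(=O)C(F)(F)F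
A6 | alternative 3 | 4-[(2S,3R)-5-bromo-3-(hydroxymethyl)-7-methoxy-2,3-dihydrobenzofuran-2-yl]-2,6-dimethoxyphenol | Brc1cc(OC)c2c(c1)[C@H](CO)[C@@H](c1cc(OC)c(O)c(OC)c1)O2
A7 | alternative 3 | (2R)-2-(5-bromo-2-hydroxy-3-methoxyphenyl)-3-(4-hydroxy-3,5-dimethoxyphenyl)propan-1-ol | Brc1cc(OC)c(O)c(c1)[C@H](CO)Cc1cc(OC)c(O)c(OC)c1
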